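**Retrosynthetic overview**
1. Endgame: both CH2CO2H groups are unmasked last from N-acyl oxazolidinones. The halves are joined by forming C2'–C3' of the isocitrate of half A, by a copper bis(oxazoline) Mukaiyama–Michael addition of the silyl ketene acetal of methyl O-albicanylglycolate to a fumaroyl imide already esterified to O15 of half B. The same reaction with a simple fumaroyl imide builds the isocitrate of half B.
2. Half A (gem-dimethyl drimane): rings A and B arise in one operation from a monocyclic carbinol. Ring A forms by one-carbon enlargement of a 1,2,2-trimethylcyclopentane taken from camphoric acid, and ring B by allylsilane capture of the resulting cation.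
3. Enabling feature: in ring A the CMe2 carbon C4 is bonded to C5, the neighbour of methyl-bearing C10, and across the trans A/B fusion the C4–C5 and C10–C9 bonds are antiperiplanar. Moving C4 back from C5 to C10 maps ring A (C1–C5, C10) onto a cyclopentane (C1–C4, C10) with a leaving group on exocyclic C5, and C9–C8(=C12H2) is the retron of an allylsilane.
4. Half B (15-oxygenated drimane): rings A and B arise by a titanocene radical bicyclisation of a Sharpless epoxide made from farnesol. The leftover 3-OH is then removed.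
5. Ring order: half A, ring A then ring B within the key step; half B, ring A then ring B within one radical cascade; no ring of the target is formed afterwards.

Key step: step 10

Remark: drimane numbering (C1–C15) is used for both decalin halves: 5α-H, 9α-H with equatorial C11H2O, 10β-CH3, and in half B C15 is the equatorial 4α-CH2O group. C1'–C6' is used for each isocitrate: C1' is the ester on C2', C6' the carboxyl on C3', C4'–C5' the CH2CO2H arm. (R,R)-t-Bu-box is 2,2'-(propane-2,2-diyl)bis[(4R)-4-tert-butyl-4,5-dihydro-1,3-oxazole]. (1S,3R)-Camphoric acid and this ligand are taken as commercial.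

**Half A**

Step 1
Reactants: 1 (1S,3R)-camphoric acid
Product: 2 (1S,3R)-3-{[(1,3-dioxoisoindolin-2-yl)oxy]carbonyl}-1,2,2-trimethylcyclopentane-1-carboxylic acid
Conditions: N-hydroxyphthalimide (1.0 equiv), DIC (1.05 equiv), DMAP (5 mol%), CH2Cl2, 0 °C to rt
Reagents that add atoms: N-hydroxyphthalimide, O=C1c2ccccc2C(=O)N1O
Why: Carbodiimide (Steglich-type) esterification should occur only at the secondary C3 carboxyl, because the C1 carboxyl sits on a quaternary carbon next to the CMe2 group (a transient cyclic anhydride would also be opened at its less hindered carbonyl).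

Step 2
Reactants: 2 camphoric acid 3-(N-phthalimidoyl) ester
Product: 3 (1S)-1,2,2-trimethylcyclopentane-1-carboxylic acid
Conditions: Ru(bpy)3(PF6)2 (1 mol%), Hantzsch ester (1.5 equiv), CH2Cl2, blue LED, rt
Reagents that add atoms: none
Why: Photoredox decarboxylative reduction of a redox-active ester (tin-free Barton-type decarboxylation) should remove the C3 carboxyl through a secondary radical that takes hydrogen from the Hantzsch ester, leaving the quaternary stereocentre untouched.

Step 3
Reactants: 3 (1S)-1,2,2-trimethylcyclopentane-1-carboxylic acid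
Product: 4 1-[(1S)-1,2,2-trimethylcyclopentyl]ethan-1-one
Conditions: MeLi (2.3 equiv), Et2O, 0 °C to reflux; then H2O
Reagents that add atoms: methyllithium, [Li]C
Why: Addition of methyllithium to the lithium carboxylate gives a gem-dialkoxide that collapses to the methyl ketone only on work-up (acid-to-ketone synthesis), and the crowded carbonyl rules out over-addition.

Step 4
Reactants: 4 1-[(1S)-1,2,2-trimethylcyclopentyl]ethan-1-one
Product: 5 1-[(1S)-1,2,2-trimethylcyclopentyl]pent-4-yn-1-one
Conditions: LDA (1.05 equiv), THF, −78 °C; propargyl bromide (1.2 equiv), DMPU, −78 to 0 °C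
Reagents that add atoms: propargyl bromide, C#CCBr
Why: In this kinetic enolate alkylation the ketone has α-hydrogens on the methyl side only, so a single enolate forms and is propargylated (SN2) to create the C6–C7 bond.

Step 5
Reactants: 5 1-[(1S)-1,2,2-trimethylcyclopentyl]pent-4-yn-1-one
Product: 6 (1S)-1-[(1S)-1,2,2-trimethylcyclopentyl]pent-4-yn-1-ol
Conditions: (R)-Me-CBS oxazaborolidine (20 mol%), catecholborane (2 equiv), toluene, −78 to −40 °C; aqueous work-up
Reagents that add atoms: none
Why: In the Corey–Bakshi–Shibata reduction the tert-alkyl group acts as the large and the butynyl chain as the small substituent, so the (R)-catalyst should give the (S)-carbinol at C5 under reagent control, while catecholborane leaves the alkyne alone at low temperature.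

Step 6
Reactants: 6 (1S)-1-[(1S)-1,2,2-trimethylcyclopentyl]pent-4-yn-1-ol
Product: 7 (6S)-6-[(1S)-1,2,2-trimethylcyclopentyl]hex-2-yne-1,6-diol
Conditions: n-BuLi (2.2 equiv), THF, −78 °C; (CH2O)n, −78 °C to rt; H2O
Reagents that add atoms: paraformaldehyde (as formaldehyde), C=O
Why: Hydroxymethylation of the lithium acetylide (alkoxide/acetylide dianion) adds C11 as a propargylic alcohol.

Step 7
Reactants: 7 (6S)-6-[(1S)-1,2,2-trimethylcyclopentyl]hex-2-yne-1,6-diol
Product: 8 (2Z,6S)-3-iodo-6-[(1S)-1,2,2-trimethylcyclopentyl]hex-2-ene-1,6-diol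
Conditions: NaAlH2(OCH2CH2OMe)2 (Red-Al, 3.5 equiv), THF, 0 °C to rt; then I2, −78 to 0 °C
Reagents that add atoms: iodine, II
Why: Hydroxyl-directed trans-hydroalumination places aluminium on C8 cis to the CH2O group, and iodinolysis with retention gives the (Z)-3-iodoallylic alcohol, which fixes C7 trans to C11.

Step 8
Reactants: 8 (2Z,6S)-3-iodo-6-[(1S)-1,2,2-trimethylcyclopentyl]hex-2-ene-1,6-diol
Product: 9 (2Z,6S)-3-[(trimethylsilyl)methyl]-6-[(1S)-1,2,2-trimethylcyclopentyl]hex-2-ene-1,6-diol
Conditions: Me3SiCH2MgCl (4 equiv), Pd(PPh3)4 (5 mol%), THF, rt to 45 °C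
Reagents that add atoms: (trimethylsilyl)methylmagnesium chloride, C[Si](C)(C)C[Mg]Cl
Why: Kumada cross-coupling of the alkenyl iodide with this β-hydrogen-free Grignard reagent proceeds with retention of geometry and installs the allylsilane, the two hydroxyls being carried as magnesium alkoxides.

Step 9
Reactants: 9 (2Z,6S)-3-[(trimethylsilyl)methyl]-6-[(1S)-1,2,2-trimethylcyclopentyl]hex-2-ene-1,6-diol
Product: 10 methyl 2-{[(2Z,6S)-6-hydroxy-3-[(trimethylsilyl)methyl]-6-[(1S)-1,2,2-trimethylcyclopentyl]hex-2-en-1-yl]oxy}acetate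
Conditions: NaH (1.05 equiv), BrCH2CO2Me (1.1 equiv), Bu4NI (10 mol%), THF, 0 °C
Reagents that add atoms: methyl bromoacetate, COC(=O)CBr
Why: Williamson etherification should take place only at the unhindered primary allylic alkoxide, since the secondary carbinol next to the quaternary carbon is too crowded, and the C11–O–C2' ether is thereby made before C11 becomes hindered.

Step 10
Reactants: 10 methyl 2-{[(2Z,6S)-6-hydroxy-3-[(trimethylsilyl)methyl]-6-[(1S)-1,2,2-trimethylcyclopentyl]hex-2-en-1-yl]oxy}acetate
Product: 12 methyl 2-{[(5S,9S,10S)-drim-8(12)-en-11-yl]oxy}acetate (methyl O-albicanylglycolate), via secondary triflate 11 (not isolated)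
Conditions: Tf2O (1.2 equiv), 2,6-di-tert-butyl-4-methylpyridine (3 equiv), CH2Cl2, −78 to −20 °C; aq NaHCO3
Reagents that add atoms: trifluoromethanesulfonic anhydride, O=S(=O)(OS(=O)(=O)C(F)(F)F)C(F)(F)F (its CF3SO2 group stands in 11 only)
Why: Proposed new method: triflation of the neopentyl-type C5 carbinol gives 11, whose C–O bond should ionise below −20 °C with participation of the antiperiplanar C10–C4 σ bond, so the CMe2 carbon C4 shifts from C10 to C5 (Wagner–Meerwein 1,2-shift, cyclopentylcarbinyl to cyclohexyl), the tertiary C10 cation is taken at once by C9 of the allylsilane, and loss of the silyl group from the β-silyl C8 cation leaves the C8=C12 methylene. The closest known reaction types are the solvolytic ring enlargement of 1-methylcyclopentylcarbinyl sulfonates, the cuprenyl-to-chamigrenyl shift of terpene biosynthesis and the allylsilane-terminated cation–olefin cyclisation of monocyclic tertiary cations; the only new element is that the first feeds the second in one flask. Ring A is made by ring enlargement of the five-membered ring (C4–C5 formed, C4–C10 broken) and ring B by a 6-endo-trig attack of the C8=C9 π bond on C10 through a chair. C5 is set by inversion of the (S)-carbinol (migration anti to the leaving group), C10 by attack of C9 anti to the departing C4, for which the (S)-quaternary carbon of 10 places the side chain equatorial and the methyl axial (trans fusion), and C9 by the (Z)-allylsilane geometry (C7 trans to C11), which puts CH2O equatorial. The step needs migration of C4 rather than of C1 or CH3, which is secured by the higher migratory aptitude of the fully substituted carbon and by relief of ring strain and of the vicinal quaternary congestion, while direct capture of C5 by the alkene would be a disfavoured 5-endo closure. The hindered pyridine keeps the medium acid-free, so protodesilylation, silyl-assisted loss of the allylic ether and isomerisation of the new alkene should stay slow.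

**Fumaroyl imides**

Step 11
Reactants: 13 monomethyl fumarate; 14 2-oxazolidinone
Product: 15 methyl (E)-4-oxo-4-(2-oxo-1,3-oxazolidin-3-yl)but-2-enoate
Conditions: DCC (1.1 equiv), DMAP (10 mol%), CH2Cl2, 0 °C to rt
Reagents that add atoms: none
Why: Carbodiimide/DMAP N-acylation of the oxazolidinone by the free acid gives the unsymmetrical fumarate whose imide end can be chelated selectively.

Step 12
Reactants: 16 mono-tert-butyl fumarate; 14 2-oxazolidinone
Product: 17 tert-butyl (E)-4-oxo-4-(2-oxo-1,3-oxazolidin-3-yl)but-2-enoate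
Conditions: DCC (1.1 equiv), DMAP (10 mol%), CH2Cl2, 0 °C to rt
Reagents that add atoms: none
Why: This is the same carbodiimide N-acylation as in step 11.

Step 13
Reactants: 17 tert-butyl (E)-4-oxo-4-(2-oxo-1,3-oxazolidin-3-yl)but-2-enoate
Product: 18 (E)-4-oxo-4-(2-oxo-1,3-oxazolidin-3-yl)but-2-enoic acid
Conditions: CF3CO2H/CH2Cl2 (1:3), rt
Reagents that add atoms: none
Why: Acidolysis of the tert-butyl ester (E1 loss of isobutene) leaves the imide and the alkene untouched.

**Half B**

Step 14
Reactants: 19 (2E,6E)-farnesol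
Product: 20 methyl 2-{[(2E,6E)-3,7,11-trimethyldodeca-2,6,10-trien-1-yl]oxy}acetate
Conditions: NaH (1.1 equiv), BrCH2CO2Me (1.2 equiv), Bu4NI (10 mol%), THF, 0 °C
Reagents that add atoms: methyl bromoacetate, COC(=O)CBr
Why: Williamson etherification of the primary allylic alkoxide installs the C11–O–C2' ether at the acyclic stage.

Step 15
Reactants: 20 methyl O-farnesylglycolate
Product: 21 methyl 2-{[(2E,6E,10E)-12-hydroxy-3,7,11-trimethyldodeca-2,6,10-trien-1-yl]oxy}acetate
Conditions: SeO2 (10 mol%), t-BuOOH (2 equiv), salicylic acid (10 mol%), CH2Cl2, 0 °C to rt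
Reagents that add atoms: tert-butyl hydroperoxide, CC(C)(C)OO
Why: Selenium dioxide allylic oxidation (ene reaction then [2,3]-shift) is (E)-selective and should prefer the electron-rich terminal isopropylidene group, placing oxygen on the methyl that becomes C15.

Step 16
Reactants: 21 12-hydroxyfarnesyl glycolate ether
Product: 22 methyl 2-{[(2E,6E)-9-[(2S,3S)-3-(hydroxymethyl)-3-methyloxiran-2-yl]-3,7-dimethylnona-2,6-dien-1-yl]oxy}acetate
Conditions: Ti(OiPr)4 (10 mol%), L-(+)-diethyl tartrate (12 mol%), t-BuOOH (2 equiv), 4 Å MS, CH2Cl2, −20 °C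
Reagents that add atoms: tert-butyl hydroperoxide, CC(C)(C)OO
Why: Sharpless asymmetric epoxidation touches only the allylic-alcohol alkene, and with L-(+)-tartrate an (E)-allylic alcohol gives the (2S,3S)-epoxy alcohol, which sets C3 as (S).

Step 17
Reactants: 22 (2S,3S)-epoxy alcohol
Product: 23 tert-butyldiphenylsilyl ether of 22
Conditions: TBDPSCl (1.1 equiv), imidazole (2 equiv), CH2Cl2, rt
Reagents that add atoms: tert-butyl(chloro)diphenylsilane, CC(C)(C)[Si](Cl)(c1ccccc1)c1ccccc1
Why: Silylation protects O15 with a bulky group that is also meant to steer the next step.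

Step 18
Reactants: 23 epoxy silyl ether
Product: 25 methyl 2-{[3β-hydroxy-15-(tert-butyldiphenylsilyloxy)drim-8(12)-en-11-yl]oxy}acetate, via trimethylsilyl ether 24 (not isolated)
Conditions: Cp2TiCl2 (20 mol%), Mn dust (8 equiv), Me3SiCl (4 equiv), 2,4,6-collidine (7 equiv), THF, rt; then 1 M HCl, THF, 0 °C
Reagents that add atoms: chlorotrimethylsilane, C[Si](C)(C)Cl (its Me3Si group stands in 24 only)
Why: In this radical epoxypolyene bicyclisation by trivalent titanium (Cp2TiCl formed in situ) the epoxide opens homolytically at C4, two 6-endo chair closures follow, and trapping of the C8 radical with β-hydride elimination toward the methyl gives the exocyclic alkene, while the retained C3 stereocentre orders C5, C9 and C10 and the bulky CH2OTBDPS group should take the equatorial 4α site of the planar C4 radical.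

Step 19
Reactants: 25 3β-alcohol
Product: 26 3-O-(imidazol-1-ylthiocarbonyl) derivative of 25
Conditions: 1,1'-thiocarbonyldiimidazole (3 equiv), DMAP (20 mol%), ClCH2CH2Cl, 80 °C
Reagents that add atoms: 1,1'-thiocarbonyldiimidazole, S=C(n1ccnc1)n1ccnc1
Why: Thioacylation of the equatorial secondary alcohol under neutral conditions prepares the radical deoxygenation without touching the ester.

Step 20
Reactants: 26 thiocarbonylimidazolide
Product: 27 methyl 2-{[15-(tert-butyldiphenylsilyloxy)drim-8(12)-en-11-yl]oxy}acetate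
Conditions: Bu3SnH (2 equiv), AIBN (10 mol%), toluene, 100 °C
Reagents that add atoms: none
Why: Barton–McCombie deoxygenation removes the auxiliary 3-oxygen through a secondary radical that has no alkene within cyclisation range.

Step 21
Reactants: 27 silyl-protected half B glycolate
Product: 28 (Z)-trimethylsilyl methyl ketene acetal of 27
Conditions: LDA (1.1 equiv), THF, −78 °C; Me3SiCl (1.5 equiv), −78 °C to rt; pentane, filtration
Reagents that add atoms: chlorotrimethylsilane, C[Si](C)(C)Cl
Why: Chelation-controlled enolisation of the α-alkoxy ester followed by O-silylation should give the ketene acetal with the OSiMe3 and alkoxy groups cis.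

Step 22
Reactants: 28 ketene acetal of half B; 15 methyl fumaroyl imide
Product: 29 dimethyl (2R,3R)-2-{[15-(tert-butyldiphenylsilyloxy)drim-8(12)-en-11-yl]oxy}-3-[2-oxo-2-(2-oxo-1,3-oxazolidin-3-yl)ethyl]butanedioate
Conditions: [Cu((R,R)-t-Bu-box)](SbF6)2 (10 mol%), (CF3)2CHOH (1.1 equiv), CH2Cl2, −78 to −20 °C
Reagents that add atoms: none
Why: In this catalytic enantioselective Mukaiyama–Michael addition the divalent copper Lewis acid chelates both imide carbonyls, so only the alkene carbon β to the imide (the one bearing CO2Me) is attacked, on the face left open by the (R,R)-ligand in the square-planar s-cis complex (C3' R), while an open antiperiplanar transition state with the ketene acetal hydrogen in the crowded sector between C4' and C6' should give C2' R.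

Step 23
Reactants: 29 silyl-protected half B
Product: 30 dimethyl (2R,3R)-2-{[15-hydroxydrim-8(12)-en-11-yl]oxy}-3-[2-oxo-2-(2-oxo-1,3-oxazolidin-3-yl)ethyl]butanedioate
Conditions: HF·pyridine, pyridine, THF, 0 °C to rt
Reagents that add atoms: none
Why: Buffered fluoride desilylation frees the neopentyl 15-OH without base, so the imide, the esters and the epimerisable C2' and C3' centres should be safe.

Step 24
Reactants: 30 half B alcohol; 18 fumaric acid mono-imide
Product: 31 15-O-[(E)-4-oxo-4-(2-oxo-1,3-oxazolidin-3-yl)but-2-enoyl] derivative of 30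
Conditions: EDC·HCl (1.5 equiv), DMAP (20 mol%), CH2Cl2, 0 °C to rt
Reagents that add atoms: none
Why: Steglich esterification of the primary 15-OH with an unhindered, non-epimerisable acid makes the inter-half ester link before any stereocentre stands next to it.

**Union and endgame**

Step 25
Reactants: 12 methyl O-albicanylglycolate
Product: 32 (Z)-trimethylsilyl methyl ketene acetal of 12
Conditions: LDA (1.1 equiv), THF, −78 °C; Me3SiCl (1.5 equiv), −78 °C to rt; pentane, filtration
Reagents that add atoms: chlorotrimethylsilane, C[Si](C)(C)Cl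
Why: This is the same chelation-controlled enolisation and O-silylation as in step 21.

Step 26
Reactants: 32 ketene acetal of half A; 31 half B fumaroyl imide
Product: 33 bis(N-acyl oxazolidinone) of the target (both C5' carboxyls as 2-oxo-1,3-oxazolidin-3-yl imides; 2'R,3'R in both isocitrates)
Conditions: [Cu((R,R)-t-Bu-box)](SbF6)2 (30 mol%), (CF3)2CHOH (1.1 equiv), CH2Cl2, −78 to −20 °C
Reagents that add atoms: none
Why: The same catalyst-controlled Mukaiyama–Michael addition as in step 22 joins the halves by forming C2'–C3' and sets both centres as (R), with a higher loading to allow for binding of copper by the saturated imide of 31.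

Step 27
Reactants: 33 bis-imide
Product: 34 target compound CNP0139922.3
Conditions: LiOH (4 equiv), 30% H2O2 (16 equiv), THF/H2O (3:1), 0 °C; aq Na2SO3; 1 M HCl to pH 3
Reagents that add atoms: hydrogen peroxide, OO
Why: In the lithium hydroperoxide cleavage of N-acyl oxazolidinones the α-effect nucleophile attacks the two exocyclic imide carbonyls much faster than the methyl and neopentyl esters, and the isolated alkenes are inert to basic peroxide.

**Compound list**
1 | (1S,3R)-camphoric acid | C[C@]1(C(=O)O)CC[C@@H](C(=O)O)C1(C)C | starting material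
2 | (1S,3R)-camphoric acid 3-(N-phthalimidoyl) ester | C[C@]1(C(=O)O)CC[C@@H](C(=O)ON2C(=O)c3ccccc3C2=O)C1(C)C | intermediate
3 | (1S)-1,2,2-trimethylcyclopentane-1-carboxylic acid | C[C@]1(C(=O)O)CCCC1(C)C | intermediate
4 | 1-[(1S)-1,2,2-trimethylcyclopentyl]ethan-1-one | C[C@]1(C(C)=O)CCCC1(C)C | intermediate
5 | 1-[(1S)-1,2,2-trimethylcyclopentyl]pent-4-yn-1-one | C[C@]1(C(=O)CCC#C)CCCC1(C)C | intermediate
6 | (1S)-1-[(1S)-1,2,2-trimethylcyclopentyl]pent-4-yn-1-ol | C[C@]1([C@@H](O)CCC#C)CCCC1(C)C | intermediate
7 | (6S)-6-[(1S)-1,2,2-trimethylcyclopentyl]hex-2-yne-1,6-diol | C[C@]1([C@@H](O)CCC#CCO)CCCC1(C)C | intermediate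
8 | (2Z,6S)-3-iodo-6-[(1S)-1,2,2-trimethylcyclopentyl]hex-2-ene-1,6-diol | C[C@]1([C@@H](O)CC/C(I)=C/CO)CCCC1(C)C | intermediate
9 | (2Z,6S)-3-[(trimethylsilyl)methyl]-6-[(1S)-1,2,2-trimethylcyclopentyl]hex-2-ene-1,6-diol | C[C@]1([C@@H](O)CC/C(C[Si](C)(C)C)=C/CO)CCCC1(C)C | intermediate
10 | methyl 2-{[(2Z,6S)-6-hydroxy-3-[(trimethylsilyl)methyl]-6-[(1S)-1,2,2-trimethylcyclopentyl]hex-2-en-1-yl]oxy}acetate | C[C@]1([C@@H](O)CC/C(C[Si](C)(C)C)=C/COCC(=O)OC)CCCC1(C)C | intermediate
11 | 6-O-triflate of 10 | C[C@]1([C@@H](OS(=O)(=O)C(F)(F)F)CC/C(C[Si](C)(C)C)=C/COCC(=O)OC)CCCC1(C)C | intermediate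
12 | methyl 2-{[(5S,9S,10S)-drim-8(12)-en-11-yl]oxy}acetate | C=C1CC[C@H]2C(C)(C)CCC[C@]2(C)[C@H]1COCC(=O)OC | intermediate
13 | monomethyl fumarate | COC(=O)/C=C/C(=O)O | starting material
14 | 2-oxazolidinone | O=C1NCCO1 | starting material
15 | methyl (E)-4-oxo-4-(2-oxo-1,3-oxazolidin-3-yl)but-2-enoate | COC(=O)/C=C/C(=O)N1CCOC1=O | intermediate
16 | mono-tert-butyl fumarate | CC(C)(C)OC(=O)/C=C/C(=O)O | starting material
17 | tert-butyl (E)-4-oxo-4-(2-oxo-1,3-oxazolidin-3-yl)but-2-enoate | CC(C)(C)OC(=O)/C=C/C(=O)N1CCOC1=O | intermediate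
18 | (E)-4-oxo-4-(2-oxo-1,3-oxazolidin-3-yl)but-2-enoic acid | OC(=O)/C=C/C(=O)N1CCOC1=O | intermediate
19 | (2E,6E)-farnesol | CC(C)=CCC/C(C)=C/CC/C(C)=C/CO | starting material
20 | methyl O-[(2E,6E)-farnesyl]glycolate | CC(C)=CCC/C(C)=C/CC/C(C)=C/COCC(=O)OC | intermediate
21 | methyl O-[(2E,6E,10E)-12-hydroxyfarnesyl]glycolate | OC/C(C)=C/CC/C(C)=C/CC/C(C)=C/COCC(=O)OC | intermediate
22 | (2S,3S)-epoxy alcohol of 21 | OC[C@]1(C)O[C@H]1CC/C(C)=C/CC/C(C)=C/COCC(=O)OC | intermediate
23 | tert-butyldiphenylsilyl ether of 22 | CC(C)(C)[Si](OC[C@]1(C)O[C@H]1CC/C(C)=C/CC/C(C)=C/COCC(=O)OC)(c2ccccc2)c3ccccc3 | intermediate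
24 | 3-O-trimethylsilyl ether of 25 | CC(C)(C)[Si](OC[C@]1(C)[C@@H](O[Si](C)(C)C)CC[C@]2(C)[C@@H](COCC(=O)OC)C(=C)CC[C@@H]12)(c3ccccc3)c4ccccc4 | intermediate
25 | methyl 2-{[3β-hydroxy-15-(tert-butyldiphenylsilyloxy)drim-8(12)-en-11-yl]oxy}acetate (4α-CH2OSi, 5α-H, 9α-H, 10β-CH3) | CC(C)(C)[Si](OC[C@]1(C)[C@@H](O)CC[C@]2(C)[C@@H](COCC(=O)OC)C(=C)CC[C@@H]12)(c3ccccc3)c4ccccc4 | intermediate
26 | 3-O-(imidazol-1-ylthiocarbonyl) derivative of 25 | CC(C)(C)[Si](OC[C@]1(C)[C@@H](OC(=S)n5ccnc5)CC[C@]2(C)[C@@H](COCC(=O)OC)C(=C)CC[C@@H]12)(c3ccccc3)c4ccccc4 | intermediate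
27 | methyl 2-{[15-(tert-butyldiphenylsilyloxy)drim-8(12)-en-11-yl]oxy}acetate | CC(C)(C)[Si](OC[C@]1(C)CCC[C@]2(C)[C@@H](COCC(=O)OC)C(=C)CC[C@@H]12)(c3ccccc3)c4ccccc4 | intermediate
28 | (Z)-trimethylsilyl methyl ketene acetal of 27 | CC(C)(C)[Si](OC[C@]1(C)CCC[C@]2(C)[C@@H](CO/C=C(/OC)O[Si](C)(C)C)C(=C)CC[C@@H]12)(c3ccccc3)c4ccccc4 | intermediate
29 | dimethyl (2R,3R)-2-{[15-(tert-butyldiphenylsilyloxy)drim-8(12)-en-11-yl]oxy}-3-[2-oxo-2-(2-oxo-1,3-oxazolidin-3-yl)ethyl]butanedioate | CC(C)(C)[Si](OC[C@]1(C)CCC[C@]2(C)[C@@H](CO[C@@H](C(=O)OC)[C@@H](CC(=O)N5CCOC5=O)C(=O)OC)C(=C)CC[C@@H]12)(c3ccccc3)c4ccccc4 | intermediate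
30 | 15-hydroxy compound from 29 | OC[C@]1(C)CCC[C@]2(C)[C@@H](CO[C@@H](C(=O)OC)[C@@H](CC(=O)N3CCOC3=O)C(=O)OC)C(=C)CC[C@@H]12 | intermediate
31 | 15-O-fumaroyl imide of 30 | O=C1OCCN1C(=O)/C=C/C(=O)OC[C@]2(C)CCC[C@]3(C)[C@@H](CO[C@@H](C(=O)OC)[C@@H](CC(=O)N4CCOC4=O)C(=O)OC)C(=C)CC[C@@H]23 | intermediate
32 | (Z)-trimethylsilyl methyl ketene acetal of 12 | C=C1CC[C@H]2C(C)(C)CCC[C@]2(C)[C@H]1CO/C=C(/OC)O[Si](C)(C)C | intermediate
33 | bis(N-acyl oxazolidinone) of the target | C=C1CC[C@H]2C(C)(C)CCC[C@]2(C)[C@H]1CO[C@@H](C(=O)OC)[C@@H](CC(=O)N3CCOC3=O)C(=O)OC[C@]1(C)CCC[C@]2(C)[C@@H](CO[C@@H](C(=O)OC)[C@@H](CC(=O)N3CCOC3=O)C(=O)OC)C(=C)CC[C@@H]12 | intermediate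
34 | CNP0139922.3 | C=C1CC[C@H]2C(C)(C)CCC[C@]2(C)[C@H]1CO[C@@H](C(=O)OC)[C@@H](CC(=O)O)C(=O)OC[C@]1(C)CCC[C@]2(C)[C@@H](CO[C@@H](C(=O)OC)[C@@H](CC(=O)O)C(=O)OC)C(=C)CC[C@@H]12 | target

**Step count**
Total step count: 27. Longest linear sequence: 13 steps (steps 1–10, 25, 26, 27 from 1; equally steps 14–24, 26, 27 from 19).

**Steps most likely to fail**

1. Step 10. After ionisation, elimination or a hydride shift at the C10 cation may outrun ring closure. Migration of C1 or of the methyl group may compete with that of C4. Silyl-assisted loss of the allylic ether may consume the terminator.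
Fallback (sets out from 6, comes back at 12): the two events are separated, each being known chemistry. Alcohol 6 is mesylated (MsCl, Et3N) to the mesylate F1. This is hydrolysed in buffered aqueous acetone (NaHCO3, 50 °C). With no π-nucleophile present, the solvolytic Wagner–Meerwein ring enlargement should end by capture of water to give (2S)-2-(but-3-yn-1-yl)-1,3,3-trimethylcyclohexan-1-ol F2, whose carbinol configuration does not matter. The chemistry of steps 6 to 9 is then repeated: hydroxymethylation to the propargylic alcohol F3, Red-Al then I2 to the (Z)-iodide F4, Kumada coupling to the allylsilane diol F5, and Williamson etherification of the primary alcohol to the glycolate ether F6. Ionisation of the tertiary alcohol of F6 with SnCl4 (CH2Cl2, −78 °C) regenerates the same C10 cation, and an allylsilane-terminated cation–olefin cyclisation closes ring B to give 12.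

2. Step 26 (the same concerns apply in milder form to step 22). Turnover may be slow because the saturated imide of the acceptor binds the copper catalyst. Simple diastereoselection at C2' may erode with two bulky partners. If the sense of induction turns out opposite, the antipodal ligand is used.
Fallback (sets out from 32 and 17, comes back at 33): the halves are joined by esterification instead of C–C bond formation. Ketene acetal 32 is added under the conditions of step 22 to the small acceptor 17 to give the tert-butyl ester F7, at which stage diastereomers can be separated. Me3SiOTf/2,6-lutidine followed by water frees the C6' acid F8. This acid is esterified with alcohol 30 (2-methyl-6-nitrobenzoic anhydride, DMAP, Shiina esterification) to give 33.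

3. Step 27. The activated α-alkoxy methyl esters may be saponified in competition. The C2' alkoxy group may be lost by β-elimination under the basic peroxide conditions.
Fallback (sets out from 33, comes back at 34): base is avoided. Chelation-selective Lewis acid alcoholysis of both imides (Yb(OTf)3, 10 mol%, allyl alcohol, rt) gives the bis(allyl ester) F9. Neutral deallylation with zerovalent palladium (Pd(PPh3)4, morpholine, THF, rt) then gives 34.

**Further compounds**
F1 | step 10 | (1S)-1-[(1S)-1,2,2-trimethylcyclopentyl]pent-4-yn-1-yl methanesulfonate | C[C@]1([C@@H](OS(C)(=O)=O)CCC#C)CCCC1(C)C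
F2 | step 10 | (2S)-2-(but-3-yn-1-yl)-1,3,3-trimethylcyclohexan-1-ol | C#CCC[C@H]1C(C)(C)CCCC1(C)O
F3 | step 10 | (2S)-2-(5-hydroxypent-3-yn-1-yl)-1,3,3-trimethylcyclohexan-1-ol | OCC#CCC[C@H]1C(C)(C)CCCC1(C)O
F4 | step 10 | (2S)-2-[(3Z)-5-hydroxy-3-iodopent-3-en-1-yl]-1,3,3-trimethylcyclohexan-1-ol | OC/C=C(I)/CC[C@H]1C(C)(C)CCCC1(C)O
F5 | step 10 | (2S)-2-{(3Z)-5-hydroxy-3-[(trimethylsilyl)methyl]pent-3-en-1-yl}-1,3,3-trimethylcyclohexan-1-ol | OC/C=C(C[Si](C)(C)C)/CC[C@H]1C(C)(C)CCCC1(C)O
F6 | step 10 | methyl 2-{[(2Z)-5-[(1S)-2-hydroxy-2,6,6-trimethylcyclohexyl]-3-[(trimethylsilyl)methyl]pent-2-en-1-yl]oxy}acetate | COC(=O)COC/C=C(C[Si](C)(C)C)/CC[C@H]1C(C)(C)CCCC1(C)O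
F7 | step 26 | 4-tert-butyl 1-methyl (2R,3R)-2-{[drim-8(12)-en-11-yl]oxy}-3-[2-oxo-2-(2-oxo-1,3-oxazolidin-3-yl)ethyl]butanedioate | C=C1CC[C@H]2C(C)(C)CCC[C@]2(C)[C@H]1CO[C@@H](C(=O)OC)[C@@H](CC(=O)N3CCOC3=O)C(=O)OC(C)(C)C
F8 | step 26 | C6' carboxylic acid from F7 | C=C1CC[C@H]2C(C)(C)CCC[C@]2(C)[C@H]1CO[C@@H](C(=O)OC)[C@@H](CC(=O)N3CCOC3=O)C(=O)O
F9 | step 27 | bis(allyl ester) of the target at both C5' carboxyls | C=C1CC[C@H]2C(C)(C)CCC[C@]2(C)[C@H]1CO[C@@H](C(=O)OC)[C@@H](CC(=O)OCC=C)C(=O)OC[C@]1(C)CCC[C@]2(C)[C@@H](CO[C@@H](C(=O)OC)[C@@H](CC(=O)OCC=C)C(=O)OC)C(=C)CC[C@@H]12
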